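**Retrosynthetic overview**
1. Target ⇒ C2 propanoate (last), C9 acetate and the O7–C19 γ-lactone by acylation steps; the ten-membered ring is closed at C6–C7 by an intramolecular Nozaki–Hiyama–Kishi addition of the (Z)-C5=C6 vinyl iodide to a C7 aldehyde.
2. C8–C17 (with the C17–C19 ester) by chelation-controlled Reformatsky addition to a C8 ketone; C9–C10 by anti-aldol of a cyclopentenone α'-enolate with an achiral, non-enolisable C7–C9 aldehyde.
3. Key disconnection: the cyclohexenone ring C1–C10–C11–C12–C13–C14 comes from the cyclopentene ring C1–C10–C12–C13–C14 by insertion of C11 (α-ketol rearrangement of a 12-acetyl-12-hydroxycyclopentene). The enabling feature is the tertiary α-ketol C11(OH)(CH3)–C12(=O), next to ring-fusion carbon C10 and conjugated with C13=C14.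
4. Cyclopentenone from a 1,4-keto-aldehyde (Wacker oxidation, aldol condensation); C2 by Noyori reduction, C1 by Fráter–Seebach methylation; (Z)-vinyl iodide from propargyl alcohol.
5. Order of ring formation: cyclopentenone → cyclohexenone (ring expansion) → ten-membered carbocycle → γ-lactone.

Key step: step 15

Remark: atom labels C1–C20 are briarane positions (C1 quaternary ring-fusion C, C2 CH–O-propanoyl, C5=C6, C7 lactone CH–O, C8 C–OH, C9 CH–OAc, C10 ring-fusion CH, C11 C(OH)CH3, C12 C=O, C13=C14, C17 CH(CH3), C19 lactone C=O); metal enolates, alkoxides and organometallic forms of a substrate are treated as states of that substrate and are numbered only where a further reagent intercepts them in the same flask.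

**Route**

Step 1
Reactants: 1 prop-2-yn-1-ol
Product: 3 (2Z)-3-iodo-2-methylprop-2-en-1-ol, via carbomagnesiation adduct 2 (not isolated)
Conditions: MeMgBr (2.5 equiv), CuI (10 mol%), THF, −10 °C → rt; then I2, −40 → 0 °C
Reagents that add atoms: methylmagnesium bromide C[Mg]Br; iodine II
Why: Copper-catalysed anti-carbomagnesiation of the magnesium propargylic alkoxide places methyl on C5 and magnesium on C6 cis to the CH2O group (chelate), and iodinolysis with retention should give the Z-iodide that becomes the C5=C6 olefin.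

Step 2
Reactants: 3 (2Z)-3-iodo-2-methylprop-2-en-1-ol
Product: 4 (1Z)-3-bromo-1-iodo-2-methylprop-1-ene
Conditions: CBr4, PPh3, CH2Cl2, 0 °C
Reagents that add atoms: carbon tetrabromide BrC(Br)(Br)Br
Why: Appel bromination of a primary allylic alcohol, which does not touch the olefin geometry.

Step 3
Reactants: 5 ethyl 2-acetylpent-4-enoate; 4 (1Z)-3-bromo-1-iodo-2-methylprop-1-ene
Product: 6 ethyl (6Z)-7-iodo-6-methyl-3-oxo-2-(prop-2-en-1-yl)hept-6-enoate
Conditions: NaH (1.1 equiv), THF, 0 °C; n-BuLi (1.05 equiv), 0 °C; then 4, 0 °C → rt; 1 M HCl quench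
Reagents that add atoms: none
Why: γ-Alkylation of the acetoacetate dianion by the allylic bromide forms C3–C4 at the more reactive terminal carbanion; all n-BuLi is consumed before the vinyl iodide is added.

Step 4
Reactants: 6 β-keto ester
Product: 7 ethyl (3R,6Z)-3-hydroxy-7-iodo-6-methyl-2-(prop-2-en-1-yl)hept-6-enoate (both C2 epimers)
Conditions: [RuCl2((R)-BINAP)]2·NEt3 (1 mol%), H2 (4 atm), EtOH, 50 °C
Reagents that add atoms: none
Why: Noyori asymmetric hydrogenation of the β-keto ester through its Ru chelate, where (R)-BINAP should give the 3R carbinol (target C2); the α-centre is erased in step 5 and olefins without a directing group are not reduced by the Ru(II) halide catalyst.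

Step 5
Reactants: 7 β-hydroxy ester
Product: 8 ethyl (2S,3R,6Z)-3-hydroxy-7-iodo-2,6-dimethyl-2-(prop-2-en-1-yl)hept-6-enoate
Conditions: LDA (2.2 equiv), THF, −78 → −20 °C; MeI, DMPU, −78 → −20 °C
Reagents that add atoms: iodomethane CI
Why: Fráter–Seebach alkylation, in which MeI enters the chelated lithium alkoxide–enolate anti to the C3 chain and so sets quaternary C1 (methyl anti to O2) from C2, whichever α-epimer of 7 is used.

Step 6
Reactants: 8 hydroxy ester
Product: 9 TBS ether of 8
Conditions: TBSOTf, 2,6-lutidine, CH2Cl2, 0 °C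
Reagents that add atoms: tert-butyldimethylsilyl triflate CC(C)(C)[Si](C)(C)OS(=O)(=O)C(F)(F)F
Why: Silylation of the hindered secondary alcohol with the silyl triflate, which protects O2 until step 19.

Step 7
Reactants: 9 silyloxy ester
Product: 10 (2S,3R,6Z)-3-[(tert-butyldimethylsilyl)oxy]-7-iodo-2,6-dimethyl-2-(prop-2-en-1-yl)hept-6-enal
Conditions: DIBAL-H (1.1 equiv), CH2Cl2, −78 °C; Rochelle salt
Reagents that add atoms: none
Why: Low-temperature DIBAL-H reduction of the hindered α-quaternary ester should stop at the aldehyde because the tetrahedral aluminate is stable at −78 °C.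

Step 8
Reactants: 10 aldehyde
Product: 11 (2S,3R,6Z)-3-[(tert-butyldimethylsilyl)oxy]-7-iodo-2,6-dimethyl-2-(2-oxopropyl)hept-6-enal
Conditions: PdCl2 (10 mol%), CuCl (1 equiv), O2 (1 atm), DMF/H2O 7:1, rt
Reagents that add atoms: water O
Why: Tsuji–Wacker oxidation of the terminal olefin to the methyl ketone (Markovnikov), the trisubstituted iodo-olefin being unreactive towards Pd(II).

Step 9
Reactants: 11 keto-aldehyde
Product: 12 (4R)-4-[(1R,4Z)-1-[(tert-butyldimethylsilyl)oxy]-5-iodo-4-methylpent-4-en-1-yl]-4-methylcyclopent-2-en-1-one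
Conditions: KOH (5% aq.), MeOH/THF, rt → 50 °C
Reagents that add atoms: none
Why: Intramolecular aldol condensation (5-enolexo) of the 1,4-keto-aldehyde, in which the methyl ketone enolate adds to the non-enolisable aldehyde and dehydration gives the 4,4-disubstituted cyclopent-2-enone; C1 cannot epimerise.

Step 10
Reactants: 13 2,2-dimethoxypropane-1,3-diol
Product: 14 3-[(tert-butyldiphenylsilyl)oxy]-2,2-dimethoxypropan-1-ol
Conditions: NaH (1.0 equiv), THF, 0 °C; TBDPSCl (1.0 equiv)
Reagents that add atoms: tert-butyldiphenylsilyl chloride CC(C)(C)[Si](Cl)(c1ccccc1)c1ccccc1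
Why: Monosilylation of the symmetric diol through its monosodium alkoxide.

Step 11
Reactants: 14 mono-silyl ether
Product: 15 3-[(tert-butyldiphenylsilyl)oxy]-2,2-dimethoxypropanal
Conditions: Dess–Martin periodinane, NaHCO3, CH2Cl2, rt
Reagents that add atoms: none
Why: Dess–Martin oxidation to a non-enolisable α,α-dialkoxy aldehyde (C9, with C8 masked as the ketal and C7 as the silyl ether).

Step 12
Reactants: 12 cyclopentenone; 15 aldehyde
Product: 17 TES-protected anti-aldol adduct, via lithium aldolate 16 (not isolated)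
Conditions: LDA (1.05 equiv), THF, −78 °C; 15, −78 °C; then TESOTf (1.2 equiv), −78 → −40 °C
Reagents that add atoms: triethylsilyl triflate CC[Si](CC)(CC)OS(=O)(=O)C(F)(F)F
Why: Only C10 of 12 can be deprotonated (C14 is vinylic, C1 quaternary); the aldehyde is attacked on the enolate face anti to the large C1 side chain (cis to the C1 methyl), and the E-configured cyclic lithium enolate reacts through a Zimmerman–Traxler chair to give the anti aldol (C9 R, C10 S); silylating the aldolate in situ blocks retro-aldol.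

Step 13
Reactants: 17 silyl-protected aldol adduct
Product: 18 12α-ethynyl-12β-hydroxy carbinol
Conditions: ethynylmagnesium bromide (3 equiv), THF, −20 → 0 °C
Reagents that add atoms: ethynylmagnesium bromide C#C[Mg]Br
Why: 1,2-Addition of the acetylide to the enone carbonyl anti to the bulky C10 substituent should put the ethynyl group α and the hydroxyl β at C12; acetylides do not exchange with the vinyl iodide.

Step 14
Reactants: 18 ethynyl carbinol
Product: 20 12α-acetyl-12β-hydroxy cyclopentene, via cyclic carbonate 19 (not isolated)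
Conditions: AgOAc (10 mol%), DBU (1 equiv), CO2 (1 atm), MeCN, rt; then H2O
Reagents that add atoms: water O
Why: Silver-catalysed carboxylative cyclisation of the tertiary propargylic alcohol to the α-methylene cyclic carbonate, followed by hydrolysis, amounts to Markovnikov hydration to the methyl ketone under non-acidic conditions (no Meyer–Schuster or Rupe ionisation); C12 is not touched.

Step 15
Reactants: 20 12α-acetyl-12β-hydroxy cyclopentene
Product: 21 ring-expanded 11-hydroxy-11-methyl-cyclohex-13-en-12-one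
Conditions: KOt-Bu (0.2 equiv), 18-crown-6 (0.2 equiv), t-BuOH/THF, −20 °C → rt
Reagents that add atoms: none
Why: Base-mediated α-ketol (acyloin) rearrangement, the reaction type of the D-homoannulation of 17-hydroxy-20-keto steroids: the C12 alkoxide re-forms C12=O while the C12–C10 bond shifts to the acetyl carbon C11, so the five-membered ring C1–C10–C12–C13–C14 becomes the six-membered ring C1–C10–C11–C12–C13–C14 (ring expansion by 1,2-shift; no ring is closed by cyclisation). C11 is the only new stereocentre: in the crown-ether-separated alkoxide the C12–O⁻ and C11=O dipoles lie anti-periplanar, and with the acetyl group on the α-face (step 13) C10 then adds to the carbonyl face that leaves the new oxygen α and the methyl β (11S). The step needs C10 and not the vinylic C13 to migrate; only C10 migration brings C12=O into conjugation with C13=C14, and since ketol shifts are reversible under alkoxide catalysis the conjugated, non-enolisable 6-hydroxy-6-methylcyclohexenone should be the thermodynamic sink. The substrate feature that allows this is the tertiary carbinol C12 carrying both the acyl group and the ring bond to C10; the C8 ketal, the silyl ethers and the vinyl iodide are inert to catalytic alkoxide. Low temperature and short reaction time should keep C11 under kinetic control.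

Step 16
Reactants: 21 ring-expanded enone
Product: 22 C8 ketone with free C9–OH
Conditions: PPTS (0.3 equiv), acetone/H2O 10:1, 50 °C
Reagents that add atoms: water O
Why: Acid-catalysed ketal hydrolysis unmasks the C8 ketone and cleaves the labile triethylsilyl ether, while the TBDPS ether, the hindered TBS ether and the tertiary α-ketol are expected to survive PPTS; 22 may rest partly as a hemiketal with O11 and reacts through the open form.

Step 17
Reactants: 22 α-hydroxy ketone; 23 tert-butyl 2-bromopropanoate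
Product: 24 C8 tertiary alcohol with the C17–C19 tert-butyl ester
Conditions: Zn dust (TMSCl-activated), 23, THF, rt (preformed reagent, 4 equiv); then 22, −20 → 0 °C
Reagents that add atoms: none
Why: Reformatsky addition to the C8 ketone of an α-hydroxy ketone, in which the zinc alkoxide of O9 chelates the C8 carbonyl (Cram chelate) so that the enolate attacks anti to the C10 ring (8S); the hindered, conjugated C12 ketone stays untouched, and C17 is expected as 17R (methyl anti to the C9 branch) and remains epimerisable towards this more stable arrangement.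

Step 18
Reactants: 24 diol ester
Product: 25 C9 acetate
Conditions: Ac2O (1.5 equiv), pyridine, DMAP (cat.), CH2Cl2, 0 °C → rt
Reagents that add atoms: acetic anhydride CC(=O)OC(C)=O
Why: C9–OH is the only secondary hydroxyl, so DMAP-catalysed acetylation leaves the tertiary C8 and C11 alcohols free and blocks O9 from lactonising later.

Step 19
Reactants: 25 acetate
Product: 26 C2,C7-diol
Conditions: HF·pyridine, THF/pyridine, 0 °C → rt
Reagents that add atoms: none
Why: Fluoride-mediated cleavage of both silyl ethers under buffered, non-basic conditions (no acetyl migration); the tert-butyl ester should resist lactonisation by the neopentylic primary alcohol.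

Step 20
Reactants: 26 diol
Product: 27 C7 aldehyde
Conditions: TEMPO (10 mol%), PhI(OAc)2 (1.2 equiv), CH2Cl2, rt
Reagents that add atoms: none
Why: TEMPO/PhI(OAc)2 oxidises the primary C7 alcohol selectively beside the hindered secondary C2–OH and the tertiary alcohols and stops at the aldehyde.

Step 21
Reactants: 27 iodo-aldehyde
Product: 28 ten-membered carbocycle with 7S-OH
Conditions: CrCl2 (10 equiv), NiCl2 (1 mol%), DMSO, 2 mM, rt
Reagents that add atoms: none
Why: Intramolecular Nozaki–Hiyama–Kishi reaction, in which the alkenylchromium(III) species forms with retention of the Z geometry and adds chemoselectively to the aldehyde (ketone, esters and free hydroxyls tolerated), closing the ten-membered ring at C6–C7; attack anti to the C8–O bond with the tethered C9 branch gauche (Felkin–Anh) should give the 7S alcohol.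

Step 22
Reactants: 28 hydroxy tert-butyl ester
Product: 30 γ-lactone with free C2–OH, via hydroxy acid 29 (not isolated)
Conditions: TFA/CH2Cl2 1:4, 0 °C → rt; concentrate from toluene
Reagents that add atoms: none
Why: Acidolysis of the tert-butyl ester and spontaneous γ-lactonisation of the hydroxy acid onto O7 (five-ring closure favoured by the quaternary C8, acyl substitution with retention at C7), O9 being blocked as the acetate.

Step 23
Reactants: 30 lactone alcohol
Product: 31 target CNP0240018.1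
Conditions: propanoic anhydride (2 equiv), Et3N, DMAP (cat.), CH2Cl2, 0 °C → rt
Reagents that add atoms: propanoic anhydride CCC(=O)OC(=O)CC
Why: DMAP-catalysed acylation of the only remaining secondary hydroxyl (C2), under which the tertiary C8 and C11 alcohols should not react.

**Compound list**
1 | prop-2-yn-1-ol | C#CCO | starting material
2 | bromomagnesium (2Z)-3-(bromomagnesio)-2-methylprop-2-en-1-olate | Br[Mg]OC/C(C)=C\[Mg]Br | intermediate
3 | (2Z)-3-iodo-2-methylprop-2-en-1-ol | OC/C(C)=C\I | intermediate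
4 | (1Z)-3-bromo-1-iodo-2-methylprop-1-ene | BrC/C(C)=C\I | intermediate
5 | ethyl 2-acetylpent-4-enoate (ethyl 2-allylacetoacetate) | CCOC(=O)C(CC=C)C(C)=O | starting material
6 | ethyl (6Z)-7-iodo-6-methyl-3-oxo-2-(prop-2-en-1-yl)hept-6-enoate (racemic at C2) | CCOC(=O)C(CC=C)C(=O)CC/C(C)=C\I | intermediate
7 | ethyl (3R,6Z)-3-hydroxy-7-iodo-6-methyl-2-(prop-2-en-1-yl)hept-6-enoate (both C2 epimers) | CCOC(=O)C(CC=C)[C@H](O)CC/C(C)=C\I | intermediate
8 | ethyl (2S,3R,6Z)-3-hydroxy-7-iodo-2,6-dimethyl-2-(prop-2-en-1-yl)hept-6-enoate | CCOC(=O)[C@@](C)(CC=C)[C@H](O)CC/C(C)=C\I | intermediate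
9 | ethyl (2S,3R,6Z)-3-[(tert-butyldimethylsilyl)oxy]-7-iodo-2,6-dimethyl-2-(prop-2-en-1-yl)hept-6-enoate | CCOC(=O)[C@@](C)(CC=C)[C@H](O[Si](C)(C)C(C)(C)C)CC/C(C)=C\I | intermediate
10 | (2S,3R,6Z)-3-[(tert-butyldimethylsilyl)oxy]-7-iodo-2,6-dimethyl-2-(prop-2-en-1-yl)hept-6-enal | O=C[C@@](C)(CC=C)[C@H](O[Si](C)(C)C(C)(C)C)CC/C(C)=C\I | intermediate
11 | (2S,3R,6Z)-3-[(tert-butyldimethylsilyl)oxy]-7-iodo-2,6-dimethyl-2-(2-oxopropyl)hept-6-enal | O=C[C@@](C)(CC(C)=O)[C@H](O[Si](C)(C)C(C)(C)C)CC/C(C)=C\I | intermediate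
12 | (4R)-4-[(1R,4Z)-1-[(tert-butyldimethylsilyl)oxy]-5-iodo-4-methylpent-4-en-1-yl]-4-methylcyclopent-2-en-1-one | CC(C)(C)[Si](C)(C)O[C@H](CC/C(C)=C\I)[C@@]1(C)C=CC(=O)C1 | intermediate
13 | 2,2-dimethoxypropane-1,3-diol | COC(CO)(CO)OC | starting material
14 | 3-[(tert-butyldiphenylsilyl)oxy]-2,2-dimethoxypropan-1-ol | COC(CO)(CO[Si](c1ccccc1)(c1ccccc1)C(C)(C)C)OC | intermediate
15 | 3-[(tert-butyldiphenylsilyl)oxy]-2,2-dimethoxypropanal | COC(C=O)(CO[Si](c1ccccc1)(c1ccccc1)C(C)(C)C)OC | intermediate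
16 | lithium aldolate of 12 and 15 (C9–OLi, configuration as in 17) | CC(C)(C)[Si](C)(C)O[C@H](CC/C(C)=C\I)[C@@]1(C)C=CC(=O)[C@@H]1[C@@H](O[Li])C(OC)(OC)CO[Si](c2ccccc2)(c2ccccc2)C(C)(C)C | intermediate
17 | (4S,5S)-5-[(1R)-3-[(tert-butyldiphenylsilyl)oxy]-2,2-dimethoxy-1-[(triethylsilyl)oxy]propyl]-4-[(1R,4Z)-1-[(tert-butyldimethylsilyl)oxy]-5-iodo-4-methylpent-4-en-1-yl]-4-methylcyclopent-2-en-1-one | CC(C)(C)[Si](C)(C)O[C@H](CC/C(C)=C\I)[C@@]1(C)C=CC(=O)[C@@H]1[C@@H](O[Si](CC)(CC)CC)C(OC)(OC)CO[Si](c2ccccc2)(c2ccccc2)C(C)(C)C | intermediate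
18 | (1S,4S,5S)-5-[(1R)-3-[(tert-butyldiphenylsilyl)oxy]-2,2-dimethoxy-1-[(triethylsilyl)oxy]propyl]-4-[(1R,4Z)-1-[(tert-butyldimethylsilyl)oxy]-5-iodo-4-methylpent-4-en-1-yl]-1-ethynyl-4-methylcyclopent-2-en-1-ol | CC(C)(C)[Si](C)(C)O[C@H](CC/C(C)=C\I)[C@@]1(C)C=C[C@@](O)(C#C)[C@@H]1[C@@H](O[Si](CC)(CC)CC)C(OC)(OC)CO[Si](c2ccccc2)(c2ccccc2)C(C)(C)C | intermediate
19 | cyclic carbonate of 18 (4-methylidene-1,3-dioxolan-2-one spiro-fused at C12, O12 on the β-face) | CC(C)(C)[Si](C)(C)O[C@H](CC/C(C)=C\I)[C@@]1(C)C=C[C@@](O2)(C(=C)OC2=O)[C@@H]1[C@@H](O[Si](CC)(CC)CC)C(OC)(OC)CO[Si](c3ccccc3)(c3ccccc3)C(C)(C)C | intermediate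
20 | 1-[(1S,4S,5S)-5-[(1R)-3-[(tert-butyldiphenylsilyl)oxy]-2,2-dimethoxy-1-[(triethylsilyl)oxy]propyl]-4-[(1R,4Z)-1-[(tert-butyldimethylsilyl)oxy]-5-iodo-4-methylpent-4-en-1-yl]-1-hydroxy-4-methylcyclopent-2-en-1-yl]ethan-1-one | CC(C)(C)[Si](C)(C)O[C@H](CC/C(C)=C\I)[C@@]1(C)C=C[C@@](O)(C(C)=O)[C@@H]1[C@@H](O[Si](CC)(CC)CC)C(OC)(OC)CO[Si](c2ccccc2)(c2ccccc2)C(C)(C)C | intermediate
21 | (4S,5S,6S)-5-[(1R)-3-[(tert-butyldiphenylsilyl)oxy]-2,2-dimethoxy-1-[(triethylsilyl)oxy]propyl]-4-[(1R,4Z)-1-[(tert-butyldimethylsilyl)oxy]-5-iodo-4-methylpent-4-en-1-yl]-6-hydroxy-4,6-dimethylcyclohex-2-en-1-one | CC(C)(C)[Si](C)(C)O[C@H](CC/C(C)=C\I)[C@@]1(C)C=CC(=O)[C@@](C)(O)[C@@H]1[C@@H](O[Si](CC)(CC)CC)C(OC)(OC)CO[Si](c2ccccc2)(c2ccccc2)C(C)(C)C | intermediate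
22 | (4S,5S,6S)-5-[(1R)-3-[(tert-butyldiphenylsilyl)oxy]-1-hydroxy-2-oxopropyl]-4-[(1R,4Z)-1-[(tert-butyldimethylsilyl)oxy]-5-iodo-4-methylpent-4-en-1-yl]-6-hydroxy-4,6-dimethylcyclohex-2-en-1-one | CC(C)(C)[Si](C)(C)O[C@H](CC/C(C)=C\I)[C@@]1(C)C=CC(=O)[C@@](C)(O)[C@@H]1[C@@H](O)C(=O)CO[Si](c2ccccc2)(c2ccccc2)C(C)(C)C | intermediate
23 | tert-butyl 2-bromopropanoate (racemic) | CC(Br)C(=O)OC(C)(C)C | starting material
24 | tert-butyl (2R,3S,4R)-4-[(1S,2S,6S)-6-[(1R,4Z)-1-[(tert-butyldimethylsilyl)oxy]-5-iodo-4-methylpent-4-en-1-yl]-2-hydroxy-2,6-dimethyl-3-oxocyclohex-4-en-1-yl]-3-{[(tert-butyldiphenylsilyl)oxy]methyl}-3,4-dihydroxy-2-methylbutanoate | CC(C)(C)[Si](C)(C)O[C@H](CC/C(C)=C\I)[C@@]1(C)C=CC(=O)[C@@](C)(O)[C@@H]1[C@@H](O)[C@@](O)(CO[Si](c2ccccc2)(c2ccccc2)C(C)(C)C)[C@@H](C)C(=O)OC(C)(C)C | intermediate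
25 | 4-O-acetate of 24: tert-butyl (2R,3S,4R)-4-(acetyloxy)-3-{[(tert-butyldiphenylsilyl)oxy]methyl}-3-hydroxy-2-methyl-4-[cyclohexenyl group as in 24]butanoate | CC(C)(C)[Si](C)(C)O[C@H](CC/C(C)=C\I)[C@@]1(C)C=CC(=O)[C@@](C)(O)[C@@H]1[C@@H](OC(C)=O)[C@@](O)(CO[Si](c2ccccc2)(c2ccccc2)C(C)(C)C)[C@@H](C)C(=O)OC(C)(C)C | intermediate
26 | tert-butyl (2R,3S,4R)-4-(acetyloxy)-3-hydroxy-3-(hydroxymethyl)-4-[(1S,2S,6S)-2-hydroxy-6-[(1R,4Z)-1-hydroxy-5-iodo-4-methylpent-4-en-1-yl]-2,6-dimethyl-3-oxocyclohex-4-en-1-yl]-2-methylbutanoate | O[C@H](CC/C(C)=C\I)[C@@]1(C)C=CC(=O)[C@@](C)(O)[C@@H]1[C@@H](OC(C)=O)[C@@](O)(CO)[C@@H](C)C(=O)OC(C)(C)C | intermediate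
27 | tert-butyl (2R,3R,4R)-4-(acetyloxy)-3-formyl-3-hydroxy-4-[(1S,2S,6S)-2-hydroxy-6-[(1R,4Z)-1-hydroxy-5-iodo-4-methylpent-4-en-1-yl]-2,6-dimethyl-3-oxocyclohex-4-en-1-yl]-2-methylbutanoate | O[C@H](CC/C(C)=C\I)[C@@]1(C)C=CC(=O)[C@@](C)(O)[C@@H]1[C@@H](OC(C)=O)[C@@](O)(C=O)[C@@H](C)C(=O)OC(C)(C)C | intermediate
28 | tert-butyl (2R)-2-[(1S,2R,5Z,7S,8S,9R,10S,11S)-9-(acetyloxy)-2,7,8,11-tetrahydroxy-1,5,11-trimethyl-12-oxobicyclo[8.4.0]tetradeca-5,13-dien-8-yl]propanoate (briarane numbering) | O[C@@H]1CC/C(C)=C\[C@H](O)[C@@](O)([C@@H](C)C(=O)OC(C)(C)C)[C@H](OC(C)=O)[C@@H]2[C@]1(C)C=CC(=O)[C@@]2(C)O | intermediate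
29 | (2R)-2-[(1S,2R,5Z,7S,8S,9R,10S,11S)-9-(acetyloxy)-2,7,8,11-tetrahydroxy-1,5,11-trimethyl-12-oxobicyclo[8.4.0]tetradeca-5,13-dien-8-yl]propanoic acid (briarane numbering) | O[C@@H]1CC/C(C)=C\[C@H](O)[C@@](O)([C@@H](C)C(=O)O)[C@H](OC(C)=O)[C@@H]2[C@]1(C)C=CC(=O)[C@@]2(C)O | intermediate
30 | (1S,2R,5Z,7S,8S,9R,10S,11S,17R)-9-acetoxy-2,8,11-trihydroxy-12-oxobriara-5,13-diene 19→7 γ-lactone (2-O-despropanoyl target) | O[C@@H]1CC/C(C)=C\[C@@H]2OC(=O)[C@H](C)[C@@]2(O)[C@H](OC(C)=O)[C@@H]2[C@]1(C)C=CC(=O)[C@@]2(C)O | intermediate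
31 | (1S,2R,5Z,7S,8S,9R,10S,11S,17R)-9-acetoxy-8,11-dihydroxy-12-oxo-2-(propanoyloxy)briara-5,13-diene 19→7 γ-lactone (CNP0240018.1) | CCC(=O)O[C@@H]1CC/C(C)=C\[C@@H]2OC(=O)[C@H](C)[C@@]2(O)[C@H](OC(C)=O)[C@@H]2[C@]1(C)C=CC(=O)[C@@]2(C)O | target

**Summary and risks**

Total step count: 23. Longest linear sequence: 21 steps (steps 1–9, then 12–23); steps 10–11 make the side branch.

The three steps most likely to fail:

Step 15. The vinylic carbon C13 may migrate instead of C10, or the ketol shift may become reversible under the basic conditions and erode the facial control at C11. The fallback sets out from 17. Wittig ethylidenation (EtPPh3Br, KOt-Bu, toluene, 60 °C) gives the 12-ethylidene diene F1. OsO4 (cat.)/NMO should dihydroxylate the electron-rich exocyclic trisubstituted olefin from the α-face (anti to the C10 substituent) to the 11,12-diol F2. Parikh–Doering oxidation of the secondary hydroxyl gives the C12-epimeric ketol F3 (12α-OH, 12β-acetyl). With this epimer a chelating Lewis acid (Al(Ot-Bu)3, toluene, 60 °C) holds the two oxygens syn-periplanar, so the same C10 shift leads again to the 11S product; the fallback returns to the route at 21.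

Step 21. The ring-closing addition may take place on the wrong face of the C7 aldehyde, and oligomerisation may compete with closure of the strained ring. The fallback sets out from 27. If the cyclisation delivers the 7R alcohol F4, a Mitsunobu reaction with chloroacetic acid (PPh3, DIAD, THF, 0 °C) inverts the allylic C7 carbinol to the 7S chloroacetate F5; the hindered C2–OH and the tertiary alcohols do not react. Thiourea/NaHCO3 in EtOH then removes the chloroacetyl group beside the acetate, and the fallback returns to the route at 28.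

Step 17. Chelate control at C8 may be lost, the zinc enolate may add to the C12 ketone, or enolisation of the α-hydroxy ketone may epimerise C9. The fallback sets out from 22 and changes from a metal-enolate addition to Lewis-acid activation of the electrophile. 22 is precomplexed with MgBr2·OEt2 (3 equiv, CH2Cl2, −20 °C) so that only the C8 carbonyl is activated, as its five-membered chelate with O9. The trimethylsilyl ketene acetal of tert-butyl propanoate then adds in a Mukaiyama aldol reaction through an open transition state anti to C10. Citric acid work-up gives 24 directly, so this fallback makes no new compound (F0) and returns to the route at 24. Should C17 come out mixed by either method, the centre can be equilibrated at the lactone stage (DBU, toluene) towards the more stable 17R arrangement.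

Further compounds
F1 | step 15 | 12-ethylidene analogue of 17 (C12=CH–CH3 in place of C12=O, E/Z mixture) | CC(C)(C)[Si](C)(C)O[C@H](CC/C(C)=C\I)[C@@]1(C)C=CC(=CC)[C@@H]1[C@@H](O[Si](CC)(CC)CC)C(OC)(OC)CO[Si](c2ccccc2)(c2ccccc2)C(C)(C)C
F2 | step 15 | 11,12-diol from F1 (12α-OH, 12β-(1-hydroxyethyl), C11 epimers) | CC(C)(C)[Si](C)(C)O[C@H](CC/C(C)=C\I)[C@@]1(C)C=C[C@](O)(C(C)O)[C@@H]1[C@@H](O[Si](CC)(CC)CC)C(OC)(OC)CO[Si](c2ccccc2)(c2ccccc2)C(C)(C)C
F3 | step 15 | C12 epimer of 20 (12α-hydroxy, 12β-acetyl) | CC(C)(C)[Si](C)(C)O[C@H](CC/C(C)=C\I)[C@@]1(C)C=C[C@](O)(C(C)=O)[C@@H]1[C@@H](O[Si](CC)(CC)CC)C(OC)(OC)CO[Si](c2ccccc2)(c2ccccc2)C(C)(C)C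
F4 | step 21 | C7 epimer of 28 (7R alcohol) | O[C@@H]1CC/C(C)=C\[C@@H](O)[C@@](O)([C@@H](C)C(=O)OC(C)(C)C)[C@H](OC(C)=O)[C@@H]2[C@]1(C)C=CC(=O)[C@@]2(C)O
F5 | step 21 | 7-O-chloroacetate of 28 (7S) | O[C@@H]1CC/C(C)=C\[C@H](OC(=O)CCl)[C@@](O)([C@@H](C)C(=O)OC(C)(C)C)[C@H](OC(C)=O)[C@@H]2[C@]1(C)C=CC(=O)[C@@]2(C)O
F0 | step 17 | none | none
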